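The time of reading is the first thing to turn: winter is read at 6.0 d and dawn at 4.0 d, both from c(starting complex) = 0.14 M and c(incoming ligand) = 0.0700 M, with two earlier runs beside them.

| flask | starting complex | incoming ligand | remark | time |
|---|---|---|---|---|
| blue | 0.094 M | 0.070 M | run made earlier |  |
| red | 0.21 M | 0.070 M | run made earlier |  |
| winter | 0.14 M | 0.0700 M |  | 6.0 d |
| dawn | 0.14 M | 0.0700 M |  | 4.0 d |

| run | time / d | complex with two exchanged / % | complex with three exchanged / % | side product A / % | side product B / % | starting complex / % |
|---|---|---|---|---|---|---|
| blue | 0.417 | 3.4 | 0 | 3.0 | 0 | 82.2 |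
| blue | 0.833 | 6.2 | 0 | 7.2 | 0 | 76.3 |
| blue | 1.25 | 6.5 | 1.4 | 14.8 | 0.1 | 69.3 |
| blue | 2.50 | 9.0 | 0.8 | 18.5 | 3.4 | 63.0 |
| blue | 5.00 | 8.4 | 1.3 | 27.6 | 5.6 | 54.8 |
| red | 0.417 | 1.9 | 1.5 | 3.4 | 1.2 | 86.1 |
| red | 0.833 | 4.1 | 0 | 6.3 | 1.1 | 80.9 |
| red | 1.25 | 7.4 | 0 | 10.0 | 2.1 | 78.8 |
| red | 2.50 | 4.6 | 0.1 | 15.2 | 3.8 | 75.0 |
| red | 5.00 | 5.2 | 1.3 | 17.5 | 8.2 | 67.4 |

(scatter of a reading: 1 percentage point)



1. which of these there is most of at the end, counted by the starting complex in it, winter (side product B / complex with two exchanged / starting complex / side product A)
2. which of these there is most of at the end, counted by the starting complex in it, dawn (side product B / complex with two exchanged / starting complex / side product A)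
3. amount of the one of these that there is most of at the end, in percent of the starting complex charged, winter
4. amount of the one of these that there is most of at the end, in percent of the starting complex charged, dawn

A later reading lowers the starting complex, but more slowly: blue loses 37 percentage points up to 2.50 d and 8.2 points in the stretch up to 5.00 d. So the number to count with is the tail half-life, an apparent pseudo-first-order half-life: the time in which the starting complex would halve at the pace of a run's last two readings. Blue gives 12.4 d and red 16.2 d; both are readings and carry the scatter of 1 point.

More starting complex on the same ligand should leave a larger percent, and it does: red, with 0.21 M, reads 67.4% at 5.00 d, where blue, with 0.094 M, reads 54.8%, and red's tail reads longer. The new charge sits at the geometric mean of the two, 0.140 M, so I take geometric means as an estimate: the tail half-life of this charge comes to 14.2 d, and the level at 5.00 d to 60.8%. Incoming ligand stands at 0.070 M in both runs, so the readings show nothing of that setting.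

Counting tail half-lives from that level, my reckoning gives 57.9% for winter and 63.8% for dawn. The winter figure is twice the 27.6% of side product A in blue at 5.00 d, the higher of the two runs at that reading, so the starting complex should lead.

The forecast names starting complex for winter at 60.5% (56.5% to 64.5%) and starting complex for dawn at 64.5% (61% to 68%), noting that “The decay is slowing as ligand is used up”. Its winter value stands 2.6 points above mine.

The flasks give starting complex at 59.2% in winter and starting complex at 64.3% in dawn.

    incoming ligand ⇌ dormant form (K = 1.20, k = 3.00 × 10⁻⁶ /s)
    complex with two exchanged + incoming ligand ⇌ leaving ligand + complex with three exchanged (K = 1.10, k = 3.20 × 10⁻⁵ /M/s)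
    starting complex + incoming ligand ⇌ leaving ligand + complex with one exchanged (K = 0.350, k = 9.90 × 10⁻⁵ /M/s)
    leaving ligand + starting complex → side product B (k = 5.70 × 10⁻⁶ /M/s)
    complex with one exchanged → side product A (k = 1.20 × 10⁻⁵ /s)
    complex with one exchanged + incoming ligand ⇌ leaving ligand + complex with two exchanged (K = 13.0, k = 2.10 × 10⁻⁴ /M/s)

In winter at 6.00 d, the forward reaction of starting complex with incoming ligand, taken alone, gives the starting complex a half-life of 16 d, longer than the reading time. In that flask incoming ligand, the limiting reagent, has 7.2% of its charge left unbound, with 0.00920 M standing as dormant form, against 59% of the starting complex. Counted onward from 59.2%, the tail half-life gives 48.7% for the same winter charge read at 10 d, which stands at 51.1%. With 0.035 M of starting complex in the winter recipe instead, side product A leads with 40.8% against 32.3% of starting complex at 6.00 d.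

The readings are simulated with constants of no real substance; scatter was added.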